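**Plan**

- Retrosynthesis: cut C2–C1' (aryl addition to a chromone), then O1–C2 and C2–C3 (one-carbon annulation of an o-hydroxyacetophenone), then the two isopropenyl bonds at C3'' (C=CH2 and C–CH3), then C1''–C2'', and last C8–C1''.
- Enabling feature: C1'' is a benzylic CH2 on C8 of ring A, ortho to the phenolic oxygen that ends as O1. C8, C1'' and that oxygen are therefore the atoms of an o-quinone methide, and C2''/C3'' are the α- and carbonyl carbons of 5-methylhex-4-enal.
- Forward: ring A acetophenone (one phenol as MOM ether) → sulfonylmethylation → enamine/o-quinone methide union, which closes a temporary lactol ring on the future O1 → lactol carbon converted to isopropenyl → pyranone ring closed on the released O1 → ring B added → deprotection.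
- Stereochemistry: C2'' (R) comes from the (S)-diphenylprolinol silyl ether catalyst in the key step; C2 (S) comes from the chiral rhodium catalyst in the aryl addition.

Key step: step 4

Assumption: the (S)-configured biaryl bisphosphine in step 12 is taken to deliver the aryl group to the chromone face that gives 2S, as this ligand family does with cyclic enones; its antipode would be used if a model addition showed the opposite sense.

**Route**

Step 1
Reactants: 1 1-(2,6-dihydroxy-4-methoxyphenyl)ethanone
Product: 2 1-[2-hydroxy-4-methoxy-6-(methoxymethoxy)phenyl]ethanone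
Conditions: MOMCl (1.1 equiv), iPr2NEt, CH2Cl2, 0 °C
Reagents that add atoms: chloromethyl methyl ether, COCCl
Why: Williamson-type O-alkylation of a phenol; the two hydroxyls of 1 are equivalent, and once one is etherified the other is held in a hydrogen bond to the acetyl oxygen, which should stop the reaction at the mono-ether.

Step 2
Reactants: 2 1-[2-hydroxy-4-methoxy-6-(methoxymethoxy)phenyl]ethanone
Product: 4 1-[2-hydroxy-4-methoxy-6-(methoxymethoxy)-3-[(4-methylphenyl)sulfonylmethyl]phenyl]ethanone, via hydroxymethyl phenol 3 (not isolated)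
Conditions: aq. CH2O (1.1 equiv), TolSO2Na (1.5 equiv), AcOH, EtOH/H2O, 40 °C
Reagents that add atoms: formaldehyde, C=O; sodium p-toluenesulfinate, Cc1ccc(S(=O)[O-])cc1.[Na+]
Why: Mannich-type three-component sulfonylmethylation: formaldehyde hydroxymethylates the ring ortho to the chelated hydroxyl (the position flanked only by OH and OMe, which this class of acetophenone normally uses), the benzylic alcohol ionises through an o-quinone methide and the sulfinate adds through sulfur, while acetic acid is too weak to cleave the aryl MOM ether.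

Step 3
Reactants: 5 2-methylbut-3-en-2-ol
Product: 7 5-methylhex-4-enal, via allyl vinyl ether 6 (not isolated)
Conditions: ethyl vinyl ether (3 equiv), H3PO4 (cat.), sealed vessel, 140 °C
Reagents that add atoms: ethyl vinyl ether, C=COCC
Why: Acid-catalysed vinyl transfer followed by Claisen rearrangement of the tertiary allyl vinyl ether, whose chair [3,3] shift turns the carbinol carbon into the trisubstituted alkene and releases the aldehyde.

Step 4
Reactants: 4 1-[2-hydroxy-4-methoxy-6-(methoxymethoxy)-3-[(4-methylphenyl)sulfonylmethyl]phenyl]ethanone; 7 5-methylhex-4-enal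
Product: 10 1-[(3R)-2-hydroxy-5-methoxy-7-(methoxymethoxy)-3-(3-methylbut-2-en-1-yl)-3,4-dihydro-2H-chromen-8-yl]ethanone (anomeric mixture), via o-quinone methide 8 (not isolated), via catalyst enamine 9 (not isolated)
Conditions: (S)-α,α-diphenylprolinol TMS ether (20 mol %), Na2CO3 (1.5 equiv), 7 (1.5 equiv), CH2Cl2, 0 °C
Reagents that add atoms: none
Why: Na2CO3 deprotonates the chelated phenol of 4 and E1cB loss of p-toluenesulfinate releases o-quinone methide 8 at low stationary concentration, while 7 and the prolinol ether form the E enamine 9. The enamine α-carbon adds to the exocyclic methylene of 8 (Michael addition), which re-aromatises ring A and forms C1''–C2''; the phenoxide then closes on the iminium carbon (6-exo-trig) and hydrolysis gives the chroman-2-ol and returns the amine. This is the aminocatalytic enamine addition/annulation of aldehydes with o-quinone methides released from 2-(sulfonylmethyl)phenols, used here with a methide that has no benzylic substituent. C2'' (C3 of the lactol) is set by the catalyst: the diphenyl(silyloxy)methyl group shields one face of the s-trans E enamine, so the (S) catalyst should give R, the same sense as in its Michael additions to nitroalkenes. The step needs C- rather than N-alkylation of the amine and a single site of methide formation; the first should follow from fast enamine formation with excess aldehyde at a hindered nitrogen, the second from the MOM ether, which leaves only one phenol able to form a quinone methide. The lactol keeps the aldehyde masked, which guards C2'' against enamine-mediated epimerisation and marks the oxygen that becomes O1.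

Step 5
Reactants: 10 1-[(3R)-2-hydroxy-5-methoxy-7-(methoxymethoxy)-3-(3-methylbut-2-en-1-yl)-3,4-dihydro-2H-chromen-8-yl]ethanone
Product: 12 1-[2-hydroxy-3-[(2R)-2-(1-hydroxyethyl)-5-methylhex-4-en-1-yl]-4-methoxy-6-(methoxymethoxy)phenyl]ethanone (both carbinol epimers), via open-chain aldehyde 11 (not isolated)
Conditions: MeMgBr (2.3 equiv), THF, −78 to −20 °C; then H2O
Reagents that add atoms: methylmagnesium bromide, C[Mg]Br
Why: Grignard addition to a lactol through its ring-opened aldehyde: the first equivalent deprotonates and opens the hemiacetal to the bromomagnesium phenoxide, which together with the two ortho substituents deactivates the acetyl group, so that at low temperature the second equivalent should add only to the aldehyde and faster than it enolises it; the new carbinol centre is formed without control and is removed in step 6.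

Step 6
Reactants: 12 1-[2-hydroxy-3-[(2R)-2-(1-hydroxyethyl)-5-methylhex-4-en-1-yl]-4-methoxy-6-(methoxymethoxy)phenyl]ethanone
Product: 13 (3R)-3-[[3-acetyl-2-hydroxy-6-methoxy-4-(methoxymethoxy)phenyl]methyl]-6-methylhept-5-en-2-one
Conditions: Dess–Martin periodinane (1.3 equiv), CH2Cl2, 0 °C to rt
Reagents that add atoms: none
Why: Dess–Martin oxidation of the secondary alcohol under neutral, non-enolising conditions, which should leave the hydrogen-bonded phenol, the MOM ether and the α stereocentre untouched.

Step 7
Reactants: 13 (3R)-3-[[3-acetyl-2-hydroxy-6-methoxy-4-(methoxymethoxy)phenyl]methyl]-6-methylhept-5-en-2-one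
Product: 14 1-[2-hydroxy-4-methoxy-6-(methoxymethoxy)-3-[(2R)-5-methyl-2-(prop-1-en-2-yl)hex-4-en-1-yl]phenyl]ethanone
Conditions: Ph3PCH3Br (3.5 equiv), KOtBu (3.3 equiv), THF, 0 °C to rt
Reagents that add atoms: methyltriphenylphosphonium bromide, C[P+](c1ccccc1)(c1ccccc1)c1ccccc1.[Br-]
Why: Wittig methylenation: the ylide first deprotonates the phenol, and the resulting phenoxide makes the hindered aryl ketone inert, so that only the aliphatic methyl ketone is olefinated; this ketone is deprotonated mainly on its methyl side, so C2'' should keep its configuration.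

Step 8
Reactants: 14 1-[2-hydroxy-4-methoxy-6-(methoxymethoxy)-3-[(2R)-5-methyl-2-(prop-1-en-2-yl)hex-4-en-1-yl]phenyl]ethanone
Product: 16 7-methoxy-5-(methoxymethoxy)-8-[(2R)-5-methyl-2-(prop-1-en-2-yl)hex-4-en-1-yl]-4H-chromen-4-one, via enaminone 15 (not isolated)
Conditions: Me2NCH(OMe)2 (3 equiv), toluene, 95 °C; then AcOH, 60 °C
Reagents that add atoms: N,N-dimethylformamide dimethyl acetal, COC(OC)N(C)C
Why: Condensation of the acetyl methyl group with the amide acetal gives the enaminone, and mild acid then promotes 6-endo-trig oxa-Michael addition of the only free phenol with loss of dimethylamine (enaminone route to chromones), which places O1 next to the carbon that bears the lavandulyl chain; acetic acid should spare the MOM ether.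

Step 9
Reactants: 17 4-methoxybenzene-1,3-diol
Product: 18 1-methoxy-2,4-bis(methoxymethoxy)benzene
Conditions: MOMCl (2.5 equiv), iPr2NEt, CH2Cl2, 0 °C to rt, N2
Reagents that add atoms: chloromethyl methyl ether, COCCl
Why: Double Williamson-type O-alkylation of both phenols under an amine base, run under inert gas because the free trioxygenated benzene is air-sensitive.

Step 10
Reactants: 18 1-methoxy-2,4-bis(methoxymethoxy)benzene
Product: 19 1-bromo-5-methoxy-2,4-bis(methoxymethoxy)benzene
Conditions: NBS (1.05 equiv), MeCN, 0 °C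
Reagents that add atoms: N-bromosuccinimide, O=C1CCC(=O)N1Br
Why: Electrophilic aromatic bromination at the one position that is para to one MOM ether and ortho to the other without lying between two substituents.

Step 11
Reactants: 19 1-bromo-5-methoxy-2,4-bis(methoxymethoxy)benzene
Product: 22 [5-methoxy-2,4-bis(methoxymethoxy)phenyl]boronic acid, via aryllithium 20 (not isolated), via lithium borate 21 (not isolated)
Conditions: n-BuLi (1.1 equiv), THF, −78 °C; B(OiPr)3; then H2O
Reagents that add atoms: triisopropyl borate, CC(C)OB(OC(C)C)OC(C)C; water, O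
Why: Bromine–lithium exchange at low temperature, trapping of the aryllithium with the borate ester and hydrolysis on work-up, a standard route to ortho-alkoxy arylboronic acids.

Step 12
Reactants: 16 7-methoxy-5-(methoxymethoxy)-8-[(2R)-5-methyl-2-(prop-1-en-2-yl)hex-4-en-1-yl]-4H-chromen-4-one; 22 [5-methoxy-2,4-bis(methoxymethoxy)phenyl]boronic acid
Product: 23 (2S)-7-methoxy-2-[5-methoxy-2,4-bis(methoxymethoxy)phenyl]-5-(methoxymethoxy)-8-[(2R)-5-methyl-2-(prop-1-en-2-yl)hex-4-en-1-yl]-2,3-dihydro-4H-chromen-4-one
Conditions: [Rh(OH)(cod)]2 (3 mol %), (S)-MeO-F12-BIPHEP (7 mol %), 22 (3 equiv), toluene/H2O, 50 °C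
Reagents that add atoms: none
Why: Rhodium-catalysed asymmetric conjugate addition of an arylboronic acid to a chromone (Hayashi–Miyaura reaction): transmetalation gives an aryl-rhodium species that inserts C2=C3 and the oxa-π-allyl is protonated by water; the chiral bisphosphine selects the enone face and so sets C2 as S independently of the remote C2'' centre, and the base-free medium should avoid ring opening of the flavanone.

Step 13
Reactants: 23 (2S)-7-methoxy-2-[5-methoxy-2,4-bis(methoxymethoxy)phenyl]-5-(methoxymethoxy)-8-[(2R)-5-methyl-2-(prop-1-en-2-yl)hex-4-en-1-yl]-2,3-dihydro-4H-chromen-4-one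
Product: 24 (2S)-2-(2,4-dihydroxy-5-methoxyphenyl)-5-hydroxy-7-methoxy-8-[(2R)-5-methyl-2-(prop-1-en-2-yl)hex-4-en-1-yl]-2,3-dihydro-4H-chromen-4-one
Conditions: 3 M aq. HCl, MeOH, 40 °C
Reagents that add atoms: none
Why: Acid-catalysed acetal exchange of the three MOM ethers with methanol; with no free hydroxyl ortho to the lavandulyl chain the alkenes have no cyclisation path, and the short, mild exposure should not open the pyranone ring at C2.

**Compound list**

1 | 1-(2,6-dihydroxy-4-methoxyphenyl)ethanone | CC(=O)c1c(O)cc(OC)cc1O | starting material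
2 | 1-[2-hydroxy-4-methoxy-6-(methoxymethoxy)phenyl]ethanone | CC(=O)c1c(O)cc(OC)cc1OCOC | intermediate
3 | 1-[2-hydroxy-3-(hydroxymethyl)-4-methoxy-6-(methoxymethoxy)phenyl]ethanone | CC(=O)c1c(OCOC)cc(OC)c(CO)c1O | intermediate (not isolated)
4 | 1-[2-hydroxy-4-methoxy-6-(methoxymethoxy)-3-[(4-methylphenyl)sulfonylmethyl]phenyl]ethanone | CC(=O)c1c(OCOC)cc(OC)c(CS(=O)(=O)c2ccc(C)cc2)c1O | intermediate
5 | 2-methylbut-3-en-2-ol | C=CC(C)(C)O | starting material
6 | 3-(ethenyloxy)-3-methylbut-1-ene | C=COC(C)(C)C=C | intermediate (not isolated)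
7 | 5-methylhex-4-enal | CC(C)=CCCC=O | intermediate
8 | 2-acetyl-5-methoxy-3-(methoxymethoxy)-6-methylidenecyclohexa-2,4-dien-1-one | CC(=O)C1=C(OCOC)C=C(OC)C(=C)C1=O | intermediate (not isolated)
9 | (2S)-2-[diphenyl(trimethylsilyloxy)methyl]-1-[(1E)-5-methylhexa-1,4-dien-1-yl]pyrrolidine | CC(C)=CC/C=C/N1CCC[C@H]1C(O[Si](C)(C)C)(c1ccccc1)c1ccccc1 | intermediate (not isolated)
10 | 1-[(3R)-2-hydroxy-5-methoxy-7-(methoxymethoxy)-3-(3-methylbut-2-en-1-yl)-3,4-dihydro-2H-chromen-8-yl]ethanone, both anomers at C2 | CC(=O)c1c(OCOC)cc(OC)c2c1OC(O)[C@H](CC=C(C)C)C2 | intermediate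
11 | (2R)-2-[[3-acetyl-2-hydroxy-6-methoxy-4-(methoxymethoxy)phenyl]methyl]-5-methylhex-4-enal, present as its bromomagnesium phenoxide | CC(=O)c1c(OCOC)cc(OC)c(C[C@@H](CC=C(C)C)C=O)c1O | intermediate (not isolated)
12 | 1-[2-hydroxy-3-[(2R)-2-(1-hydroxyethyl)-5-methylhex-4-en-1-yl]-4-methoxy-6-(methoxymethoxy)phenyl]ethanone, both carbinol epimers | CC(=O)c1c(OCOC)cc(OC)c(C[C@@H](CC=C(C)C)C(C)O)c1O | intermediate
13 | (3R)-3-[[3-acetyl-2-hydroxy-6-methoxy-4-(methoxymethoxy)phenyl]methyl]-6-methylhept-5-en-2-one, in equilibrium with its cyclic hemiketal | CC(=O)c1c(OCOC)cc(OC)c(C[C@@H](CC=C(C)C)C(C)=O)c1O | intermediate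
14 | 1-[2-hydroxy-4-methoxy-6-(methoxymethoxy)-3-[(2R)-5-methyl-2-(prop-1-en-2-yl)hex-4-en-1-yl]phenyl]ethanone | CC(=O)c1c(OCOC)cc(OC)c(C[C@@H](CC=C(C)C)C(C)=C)c1O | intermediate
15 | (2E)-3-(dimethylamino)-1-[2-hydroxy-4-methoxy-6-(methoxymethoxy)-3-[(2R)-5-methyl-2-(prop-1-en-2-yl)hex-4-en-1-yl]phenyl]prop-2-en-1-one | CN(C)/C=C/C(=O)c1c(OCOC)cc(OC)c(C[C@@H](CC=C(C)C)C(C)=C)c1O | intermediate (not isolated)
16 | 7-methoxy-5-(methoxymethoxy)-8-[(2R)-5-methyl-2-(prop-1-en-2-yl)hex-4-en-1-yl]-4H-chromen-4-one | O=C1C=COc2c1c(OCOC)cc(OC)c2C[C@@H](CC=C(C)C)C(C)=C | intermediate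
17 | 4-methoxybenzene-1,3-diol | COc1ccc(O)cc1O | starting material
18 | 1-methoxy-2,4-bis(methoxymethoxy)benzene | COc1ccc(OCOC)cc1OCOC | intermediate
19 | 1-bromo-5-methoxy-2,4-bis(methoxymethoxy)benzene | COc1cc(Br)c(OCOC)cc1OCOC | intermediate
20 | [5-methoxy-2,4-bis(methoxymethoxy)phenyl]lithium | [Li]c1cc(OC)c(OCOC)cc1OCOC | intermediate (not isolated)
21 | lithium [5-methoxy-2,4-bis(methoxymethoxy)phenyl]tri(propan-2-yloxy)borate | [Li+].CC(C)O[B-](OC(C)C)(OC(C)C)c1cc(OC)c(OCOC)cc1OCOC | intermediate (not isolated)
22 | [5-methoxy-2,4-bis(methoxymethoxy)phenyl]boronic acid | COc1cc(B(O)O)c(OCOC)cc1OCOC | intermediate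
23 | (2S)-7-methoxy-2-[5-methoxy-2,4-bis(methoxymethoxy)phenyl]-5-(methoxymethoxy)-8-[(2R)-5-methyl-2-(prop-1-en-2-yl)hex-4-en-1-yl]-2,3-dihydro-4H-chromen-4-one | C=C(C)[C@H](CC=C(C)C)Cc1c(OC)cc(OCOC)c2c1O[C@H](c1cc(OC)c(OCOC)cc1OCOC)CC2=O | intermediate
24 | (2S)-2-(2,4-dihydroxy-5-methoxyphenyl)-5-hydroxy-7-methoxy-8-[(2R)-5-methyl-2-(prop-1-en-2-yl)hex-4-en-1-yl]-2,3-dihydro-4H-chromen-4-one | C=C(C)[C@H](CC=C(C)C)Cc1c(OC)cc(O)c2c1O[C@H](c1cc(OC)c(O)cc1O)CC2=O | target

**Step count and risks**

Total step count: 13. Longest linear sequence: 9 steps (steps 1, 2, 4, 5, 6, 7, 8, 12 and 13, from 1).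

Steps most likely to fail:

Step 4. The unsubstituted o-quinone methide may oligomerise or alkylate the catalyst nitrogen faster than it meets the enamine, and facial control at the enamine may be incomplete. The fallback replaces catalytic enamine control by a stoichiometric chiral hydrazone and sets out from 7 and 4. Condensation of 7 with (R)-1-amino-2-(methoxymethyl)pyrrolidine should give the hydrazone (E)-N-[(2R)-2-(methoxymethyl)pyrrolidin-1-yl]-5-methylhex-4-en-1-imine F1. Its azaenolate (LDA, THF, −78 °C) is used in twofold amount against 4, so that one equivalent releases 8 and the second adds to it under auxiliary control, giving the C-benzylated hydrazone 1-[2-hydroxy-4-methoxy-6-(methoxymethoxy)-3-[(2R)-2-[(E)-[[(2R)-2-(methoxymethyl)pyrrolidin-1-yl]imino]methyl]-5-methylhex-4-en-1-yl]phenyl]ethanone F2. Cleavage with aqueous oxalic acid/Et2O frees the aldehyde, which closes to the lactol, and the route is rejoined at 10.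

Step 12. Transmetalation and insertion may be too slow with an ortho-substituted, protodeboronation-prone boronic acid on an electron-rich chromone crowded at C5 and C8, and facial control may erode. The fallback builds ring C by the chalcone route and sets out from 14 and 20. Quenching 20 with DMF should give 5-methoxy-2,4-bis(methoxymethoxy)benzaldehyde F3. Claisen–Schmidt condensation with 14 (KOH, EtOH) then gives (2E)-1-[2-hydroxy-4-methoxy-6-(methoxymethoxy)-3-[(2R)-5-methyl-2-(prop-1-en-2-yl)hex-4-en-1-yl]phenyl]-3-[5-methoxy-2,4-bis(methoxymethoxy)phenyl]prop-2-en-1-one F4. Oxa-Michael ring closure (NaOAc, EtOH, reflux) through the only free phenol gives 23 together with its C2 epimer, (2R)-7-methoxy-2-[5-methoxy-2,4-bis(methoxymethoxy)phenyl]-5-(methoxymethoxy)-8-[(2R)-5-methyl-2-(prop-1-en-2-yl)hex-4-en-1-yl]-2,3-dihydro-4H-chromen-4-one F5. The two are diastereomers and are separated by preparative HPLC, the unwanted one being re-equilibrated through the chalcone with base; the route is rejoined at 23.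

Step 2. Hydroxymethylation may occur at the other free ring position, the benzylic cation may be captured by a second arene to give a methylene-bridged dimer, or the MOM ether may be lost in the acidic medium. The fallback separates the C–C and C–S bond formations under non-acidic conditions and sets out from 2. A phenol-directed Mannich reaction (aq. Me2NH, aq. CH2O, EtOH, rt) should give 1-[3-[(dimethylamino)methyl]-2-hydroxy-4-methoxy-6-(methoxymethoxy)phenyl]ethanone F6. Heating F6 with TolSO2Na in DMF at 100 °C exchanges the amine for the sulfinate through the thermally released o-quinone methide, and the route is rejoined at 4.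

Further compounds
F1 | step 4 | (E)-N-[(2R)-2-(methoxymethyl)pyrrolidin-1-yl]-5-methylhex-4-en-1-imine | CC(C)=CCC/C=N/N1CCC[C@@H]1COC
F2 | step 4 | 1-[2-hydroxy-4-methoxy-6-(methoxymethoxy)-3-[(2R)-2-[(E)-[[(2R)-2-(methoxymethyl)pyrrolidin-1-yl]imino]methyl]-5-methylhex-4-en-1-yl]phenyl]ethanone | CC(=O)c1c(OCOC)cc(OC)c(C[C@@H](CC=C(C)C)/C=N/N2CCC[C@@H]2COC)c1O
F3 | step 12 | 5-methoxy-2,4-bis(methoxymethoxy)benzaldehyde | COc1cc(C=O)c(OCOC)cc1OCOC
F4 | step 12 | (2E)-1-[2-hydroxy-4-methoxy-6-(methoxymethoxy)-3-[(2R)-5-methyl-2-(prop-1-en-2-yl)hex-4-en-1-yl]phenyl]-3-[5-methoxy-2,4-bis(methoxymethoxy)phenyl]prop-2-en-1-one | O=C(/C=C/c1cc(OC)c(OCOC)cc1OCOC)c1c(OCOC)cc(OC)c(C[C@@H](CC=C(C)C)C(C)=C)c1O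
F5 | step 12 | (2R)-7-methoxy-2-[5-methoxy-2,4-bis(methoxymethoxy)phenyl]-5-(methoxymethoxy)-8-[(2R)-5-methyl-2-(prop-1-en-2-yl)hex-4-en-1-yl]-2,3-dihydro-4H-chromen-4-one | C=C(C)[C@H](CC=C(C)C)Cc1c(OC)cc(OCOC)c2c1O[C@@H](c1cc(OC)c(OCOC)cc1OCOC)CC2=O
F6 | step 2 | 1-[3-[(dimethylamino)methyl]-2-hydroxy-4-methoxy-6-(methoxymethoxy)phenyl]ethanone | CC(=O)c1c(OCOC)cc(OC)c(CN(C)C)c1O
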